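**Retrosynthetic overview** (terpenoid numbering: C10 quaternary with C14 methyl and C1=C2 vinyl; C5 with the C4(=C3)–C15 branch; C6; C7; C8; C9; lactone C11, C12, C13)
1. Feature: on the cyclohexane C5–C6–C7–C8–C9–C10 the C6 carbinol sits next to C7, the β-carbon of the cis-fused α-methylene γ-lactone (C7–C11(=C13)–C12(=O)–O–C8). C6 (an aldehyde carbon) and C7 (a butenolide β-carbon) are both acceptor carbons, so the C6–C7 bond is made with reversed polarity at C6 through a ketyl.
2. The cyclohexane is the last ring formed: SmI2 closes C6–C7 on a seco-aldehyde carrying an α-(phenylthiomethyl)butenolide, and loss of PhS from C13 uncovers C11=C13. The γ-lactone ring comes from the chiral pool (C8) and is converted into the butenolide beforehand.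
3. Butenolide from the saturated lactone by selenenylation, formaldehyde aldol, selenoxide elimination and Hata sulfenylation, with the C9 isobutyrate already in place; no base meets the butenolide γ-proton.
4. C9–C10 (sets C9 and C10) by allylboration of (S)-5-oxotetrahydrofuran-2-carbaldehyde with an (E)-γ,γ-disubstituted allylboronate, itself from Ni-catalysed 1,4-hydroboration of a 2-substituted 1,3-diene.
5. The diene (carrying C5) from α-methylenation, half-reduction and Wittig reaction of an (R)-β-alkenyl butyrolactone, made by cuprate addition to a menthyloxybutenolide (the auxiliary sets C5).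

Key step: step 18

Remark on the chemistry: the (5S)-(+)-menthyloxybutenolide of step 4 (antipode of the common (−)-menthol-derived reagent) is taken as purchasable; it is otherwise one step from 5-hydroxyfuran-2(5H)-one and (+)-menthol.

**Route**

Step 1
Reactants: 1 (S)-5-oxotetrahydrofuran-2-carboxylic acid
Product: 2 (S)-5-(hydroxymethyl)dihydrofuran-2(3H)-one
Conditions: BH3·SMe2, THF, 0 °C to rt; MeOH quench
Reagents that add atoms: none
Why: Borane reduction of a carboxylic acid is chemoselective over the γ-lactone and does not touch C8.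

Step 2
Reactants: 2 (S)-5-(hydroxymethyl)dihydrofuran-2(3H)-one
Product: 3 (S)-5-oxotetrahydrofuran-2-carbaldehyde
Conditions: (COCl)2, DMSO, CH2Cl2, −78 °C; Et3N; filtered, used crude at once
Reagents that add atoms: none
Why: Swern oxidation under anhydrous conditions should give the hydrate-prone, configurationally labile α-acyloxy aldehyde without aqueous work-up.

Step 3
Reactants: 4 2-bromoprop-2-en-1-ol
Product: 5 [(2-bromoprop-2-en-1-yl)oxy](tert-butyl)dimethylsilane
Conditions: TBSCl, imidazole, CH2Cl2, 0 °C to rt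
Reagents that add atoms: tert-butyldimethylsilyl chloride, CC(C)(C)[Si](C)(C)Cl
Why: Silyl ether formation on a primary allylic alcohol; this silyl group becomes the C15 protecting group of the cyclisation precursor.

Step 4
Reactants: 5 [(2-bromoprop-2-en-1-yl)oxy](tert-butyl)dimethylsilane; 6 (5S)-5-{[(1S,2R,5S)-5-methyl-2-(propan-2-yl)cyclohexyl]oxy}furan-2(5H)-one
Product: 9 (4R,5S)-4-{3-[(tert-butyldimethylsilyl)oxy]prop-1-en-2-yl}-5-{[(1S,2R,5S)-5-methyl-2-(propan-2-yl)cyclohexyl]oxy}dihydrofuran-2(3H)-one, via 2-lithioallyl silyl ether 7 (not isolated), via lithium dialkenylcuprate 8 (not isolated)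
Conditions: t-BuLi (2 equiv per 5), Et2O, −78 °C; CuI (0.5 equiv per 5); then 6, −78 °C; aq NH4Cl
Reagents that add atoms: none
Why: Bromine–lithium exchange at −78 °C (where the 2-lithioallyl ether should not eliminate) and transmetallation give a Gilman cuprate whose conjugate addition to the butenolide occurs anti to the menthyloxy group, so the acetal centre sets C5.

Step 5
Reactants: 9 (4R,5S)-4-{3-[(tert-butyldimethylsilyl)oxy]prop-1-en-2-yl}-5-(menthyloxy)dihydrofuran-2(3H)-one
Product: 12 (R)-4-{3-[(tert-butyldimethylsilyl)oxy]prop-1-en-2-yl}dihydrofuran-2(3H)-one, via potassium formyl carboxylate 10 (not isolated), via potassium hydroxy carboxylate 11 (not isolated)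
Conditions: NaBH4, KOH, EtOH–H2O, 0 °C to rt; then 1 M HCl to pH 3, 0 °C
Reagents that add atoms: none
Why: Hydroxide opens the γ-alkoxy lactone (an acylal) to a carboxylate and a hemiacetal that releases menthol, NaBH4 should reduce the freed aldehyde faster than its α-carbon C5 enolises, and acidification relactonises (auxiliary removal by reduction–lactonisation) with C5 retained.

Step 6
Reactants: 12 (R)-4-{3-[(tert-butyldimethylsilyl)oxy]prop-1-en-2-yl}dihydrofuran-2(3H)-one
Product: 15 (S)-4-{3-[(tert-butyldimethylsilyl)oxy]prop-1-en-2-yl}-3-methylidenedihydrofuran-2(3H)-one, via Mannich base 13 (not isolated), via trimethylammonium iodide 14 (not isolated)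
Conditions: LiN(i-Pr)2, THF, −78 °C; Me2N=CH2 I (Eschenmoser's salt), −78 to 0 °C; MeI, MeOH, rt; aq NaHCO3, CH2Cl2
Reagents that add atoms: Eschenmoser's salt (N,N-dimethylmethyleneiminium iodide), C=[N+](C)C.[I-]
Why: Mannich reaction of the lactone enolate, quaternisation and bicarbonate-induced elimination (α-methylenation) install C14 as the exocyclic methylene under conditions too mild to move the double bond into the ring past the C5–H (same spatial arrangement at C5; the descriptor changes by priority only).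

Step 7
Reactants: 15 (S)-4-{3-[(tert-butyldimethylsilyl)oxy]prop-1-en-2-yl}-3-methylidenedihydrofuran-2(3H)-one
Product: 16 (4S)-4-{3-[(tert-butyldimethylsilyl)oxy]prop-1-en-2-yl}-3-methylidenetetrahydrofuran-2-ol (anomer mixture)
Conditions: i-Bu2AlH (1.1 equiv), CH2Cl2, −78 °C; aq potassium sodium tartrate (KNaC4H4O6)
Reagents that add atoms: none
Why: Partial reduction of a lactone to the lactol at −78 °C; 1,2-reduction is the normal course for α-methylene lactones.

Step 8
Reactants: 16 (4S)-4-{3-[(tert-butyldimethylsilyl)oxy]prop-1-en-2-yl}-3-methylidenetetrahydrofuran-2-ol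
Product: 17 (R)-2-{3-[(tert-butyldimethylsilyl)oxy]prop-1-en-2-yl}-3-methylidenepent-4-en-1-ol
Conditions: Ph3PCH3Br, KN(SiMe3)2 (2.5 equiv each), THF, 0 °C to rt
Reagents that add atoms: methyltriphenylphosphonium bromide, C[P+](c1ccccc1)(c1ccccc1)c1ccccc1.[Br-]
Why: Wittig methylenation of the ring-opened 2-substituted acrolein tautomer builds the C1=C2 vinyl group and frees the C6 hydroxyl; ylide addition to the aldehyde should outrun γ-deprotonation.

Step 9
Reactants: 17 (R)-2-{3-[(tert-butyldimethylsilyl)oxy]prop-1-en-2-yl}-3-methylidenepent-4-en-1-ol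
Product: 18 triethylsilyl ether of 17, (R)-configured
Conditions: TESCl, imidazole, CH2Cl2, 0 °C
Reagents that add atoms: chlorotriethylsilane, CC[Si](Cl)(CC)CC
Why: Silyl ether formation; triethylsilyl is chosen so that the C6 oxygen can later be freed in the presence of the C15 tert-butyldimethylsilyl ether.

Step 10
Reactants: 18 triethylsilyl ether of (R)-2-{3-[(tert-butyldimethylsilyl)oxy]prop-1-en-2-yl}-3-methylidenepent-4-en-1-ol
Product: 19 (R,E)-allylboronate: 2-[(E,4R)-3-methyl-5-[(tert-butyldimethylsilyl)oxy]methyl... pinacol boronate pinB–C2H2–C1H=C10(CH3)–C5H(CH2OSiEt3)–C4(=CH2)–CH2OTBS, with the C5 branch trans and the methyl cis to CH2B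
Conditions: Ni(cod)2 (2.5 mol %, zerovalent nickel), PCy3 (2.5 mol %), HBpin (1.1 equiv), toluene, rt
Reagents that add atoms: pinacolborane, [H]B1OC(C)(C)C(C)(C)O1
Why: Nickel-catalysed 1,4-hydroboration of the 1,3-diene: hydride goes to C14 and boron to the unhindered terminus C2 through the s-cis diene complex, which places the new methyl cis to CH2B (E alkene), while the isolated 1,1-disubstituted alkene is inert.

Step 11
Reactants: 19 (R,E)-allylboronate; 3 (S)-5-oxotetrahydrofuran-2-carbaldehyde (1.5 equiv)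
Product: 20 (5S)-5-[(1R,2S,3S)-2-ethenyl-1-hydroxy-2-methyl-4-{[(tert-butyldimethylsilyl)oxy]methyl}-3-{[(triethylsilyl)oxy]methyl}pent-4-en-1-yl]dihydrofuran-2(3H)-one
Conditions: toluene, rt to 40 °C; aq NaHCO3 work-up
Reagents that add atoms: none
Why: Allylboration through a Zimmerman–Traxler chair: the E geometry puts the C5 branch anti and the methyl syn to the new hydroxyl (C10 relative to C9), and the aldehyde is attacked anti to the lactone C8–O bond (Felkin–Anh/Cornforth control, reinforced by the cis-methyl of the reagent), which should give 9R,10S; C5 sits on the outward-pointing substituent as a spectator.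

Step 12
Reactants: 20 the C9 alcohol
Product: 21 (1R,2S,3S)-2-ethenyl-2-methyl-1-[(2S)-5-oxotetrahydrofuran-2-yl]-4-{[(tert-butyldimethylsilyl)oxy]methyl}-3-{[(triethylsilyl)oxy]methyl}pent-4-en-1-yl 2-methylpropanoate
Conditions: (i-PrCO)2O, DMAP, Et3N, CH2Cl2, rt
Reagents that add atoms: isobutyric anhydride, CC(C)C(=O)OC(=O)C(C)C
Why: DMAP-catalysed acylation of the hindered secondary alcohol, done while the lactone is still saturated so that no base-sensitive butenolide γ-proton is exposed.

Step 13
Reactants: 21 the C9 isobutyrate with saturated lactone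
Product: 23 isobutyrate 21 carrying hydroxymethyl and phenylselanyl groups at C11 (C11 epimers), via α-phenylselanyl lactone 22 (not isolated)
Conditions: LiN(i-Pr)2 (1.05 equiv), THF, −78 °C; PhSeBr; LiN(i-Pr)2 (1.1 equiv); CH2O (gas), −78 °C; aq NH4Cl
Reagents that add atoms: phenylselenenyl bromide, Br[Se]c1ccccc1; formaldehyde, C=O
Why: The lactone α-CH2 is the most acidic and most accessible C–H (more so than the tertiary α-H of the isobutyrate), so enolate selenenylation followed by aldol addition of the α-seleno enolate to formaldehyde should give the adduct; the C11 stereocentre is inconsequential.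

Step 14
Reactants: 23 the C11 hydroxymethyl selenide
Product: 25 (1R,2S,3S)-2-ethenyl-1-[(2S)-4-(hydroxymethyl)-5-oxo-2,5-dihydrofuran-2-yl]-2-methyl-4-{[(tert-butyldimethylsilyl)oxy]methyl}-3-{[(triethylsilyl)oxy]methyl}pent-4-en-1-yl 2-methylpropanoate, via selenoxide 24 (not isolated)
Conditions: NaIO4, NaHCO3, THF–H2O, 0 °C to rt
Reagents that add atoms: none
Why: Selenide oxidation and selenoxide syn-elimination, which goes away from the carbinol carbon toward C7–H and so delivers the C7=C11 butenolide bearing C13–OH; a Baylis–Hillman reaction on a γ-substituted butenolide is avoided because amine or phosphine bases would deprotonate C8 and expel the C9 ester.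

Step 15
Reactants: 25 the α-(hydroxymethyl)butenolide
Product: 26 the α-[(phenylsulfanyl)methyl]butenolide (C13–SPh; C6–OSiEt3, C15–OTBS, C9 isobutyrate)
Conditions: (PhS)2, Bu3P, THF, 0 °C to rt
Reagents that add atoms: diphenyl disulfide, c1ccc(SSc2ccccc2)cc1
Why: Hata reaction (disulfide/phosphine) converts the primary allylic alcohol into the aryl sulfide under neutral conditions; any SN2′ isomer should equilibrate by thiolate addition–elimination to the conjugated butenolide.

Step 16
Reactants: 26 the α-[(phenylsulfanyl)methyl]butenolide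
Product: 27 the C6 primary alcohol (C15–OTBS retained)
Conditions: PPTS, MeOH–CH2Cl2, 0 °C
Reagents that add atoms: none
Why: Acid-catalysed methanolysis cleaves the primary triethylsilyl ether much faster than the tert-butyldimethylsilyl ether (selective desilylation).

Step 17
Reactants: 27 the C6 primary alcohol
Product: 28 (1R,2S,3S)-2-ethenyl-3-formyl-2-methyl-1-{(2S)-5-oxo-4-[(phenylsulfanyl)methyl]-2,5-dihydrofuran-2-yl}-4-{[(tert-butyldimethylsilyl)oxy]methyl}pent-4-en-1-yl 2-methylpropanoate
Conditions: Dess–Martin periodinane, NaHCO3, CH2Cl2, 0 °C; filtered through a short silica pad, used at once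
Reagents that add atoms: none
Why: Buffered Dess–Martin oxidation is neutral, so the β,γ-unsaturated α-branched aldehyde should form without epimerisation at C5 or conjugation, and alcohol oxidation is faster than sulfide oxidation.

Step 18
Reactants: 28 the seco-aldehyde
Product: 29 the 15-O-(tert-butyldimethylsilyl) ether of the target, (5S,6R,7S,8S,9R,10S)
Conditions: SmI2 (2.2 equiv, 0.1 M in THF), THF, −78 °C, 28 added over 1 h to 5 mM, then to −40 °C; pH 7 buffer (NaH2PO4/Na2HPO4)
Reagents that add atoms: none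
Why: Proposed new method: SmI2 (divalent samarium) transfers one electron to the C6 aldehyde, the samarium-bound ketyl adds to the electron-poor β-carbon C7 of the butenolide, and the C11 radical either expels PhS• or is reduced by the second equivalent to the trivalent-samarium enolate that eliminates thiolate, both paths ending at the C11=C13 methylene; the closest known reaction types are the SmI2 ketyl–olefin cyclisation onto α,β-unsaturated esters and lactones and the addition–fragmentation of radicals on allyl sulfides. The cyclohexane closes in the 6-exo-trig mode through a chair with the C5 alkenyl branch, the C10 vinyl group and the C9 isobutyrate equatorial and the C8–O bond axial. C7 is set by the tether: it is anchored at C8, so the ketyl reaches C7 only on the lactone face that carries C9, and the ring fusion is cis. C6 is set by the samarium-bound oxygen, which takes the equatorial site of this chair, trans to both C5–C4 and C7–C11 (the anti preference known for ketyl–enoate cyclisations). The step needs the aldehyde to be reduced before the butenolide and the product α-methylene lactone to survive: aldehydes are reduced far faster than unsaturated lactones by SmI2 without HMPA at −78 °C, 28 is added slowly at high dilution, and only the two equivalents required by the redox balance are used.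

Step 19
Reactants: 29 the 15-O-silyl ether
Product: 30 target CNP0298885.1, (5S,6R,7S,8S,9R,10S)
Conditions: HF·pyridine, pyridine, THF, 0 °C to rt
Reagents that add atoms: none
Why: Buffered fluoride desilylation of the allylic silyl ether without base should spare the α-methylene lactone, the isobutyrate and the 6-hydroxy-7,8-lactone arrangement.

**Compound list**

1 | (S)-5-oxotetrahydrofuran-2-carboxylic acid | OC(=O)[C@H]1OC(=O)CC1 | starting material
2 | (S)-5-(hydroxymethyl)dihydrofuran-2(3H)-one | OC[C@H]1OC(=O)CC1 | intermediate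
3 | (S)-5-oxotetrahydrofuran-2-carbaldehyde | O=C[C@H]1OC(=O)CC1 | intermediate
4 | 2-bromoprop-2-en-1-ol | OCC(Br)=C | starting material
5 | [(2-bromoprop-2-en-1-yl)oxy](tert-butyl)dimethylsilane | C=C(Br)CO[Si](C)(C)C(C)(C)C | intermediate
6 | (5S)-5-{[(1S,2R,5S)-5-methyl-2-(propan-2-yl)cyclohexyl]oxy}furan-2(5H)-one | CC(C)[C@H]1CC[C@H](C)C[C@@H]1O[C@H]2OC(=O)C=C2 | starting material
7 | {3-[(tert-butyldimethylsilyl)oxy]prop-1-en-2-yl}lithium | [Li]C(=C)CO[Si](C)(C)C(C)(C)C | intermediate (not isolated)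
8 | lithium bis{3-[(tert-butyldimethylsilyl)oxy]prop-1-en-2-yl}cuprate | [Li+].C=C(CO[Si](C)(C)C(C)(C)C)[Cu-]C(=C)CO[Si](C)(C)C(C)(C)C | intermediate (not isolated)
9 | (4R,5S)-4-{3-[(tert-butyldimethylsilyl)oxy]prop-1-en-2-yl}-5-{[(1S,2R,5S)-5-methyl-2-(propan-2-yl)cyclohexyl]oxy}dihydrofuran-2(3H)-one (4,5-trans) | CC(C)[C@H]1CC[C@H](C)C[C@@H]1O[C@H]2OC(=O)C[C@@H]2C(=C)CO[Si](C)(C)C(C)(C)C | intermediate
10 | potassium (R)-3-formyl-4-{[(tert-butyldimethylsilyl)oxy]methyl}pent-4-enoate | [K+].[O-]C(=O)C[C@@H](C=O)C(=C)CO[Si](C)(C)C(C)(C)C | intermediate (not isolated)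
11 | potassium (R)-3-(hydroxymethyl)-4-{[(tert-butyldimethylsilyl)oxy]methyl}pent-4-enoate | [K+].[O-]C(=O)C[C@@H](CO)C(=C)CO[Si](C)(C)C(C)(C)C | intermediate (not isolated)
12 | (R)-4-{3-[(tert-butyldimethylsilyl)oxy]prop-1-en-2-yl}dihydrofuran-2(3H)-one | O=C1C[C@H](C(=C)CO[Si](C)(C)C(C)(C)C)CO1 | intermediate
13 | (3R,4R)-3-[(dimethylamino)methyl]-4-{3-[(tert-butyldimethylsilyl)oxy]prop-1-en-2-yl}dihydrofuran-2(3H)-one (trans) | O=C1[C@@H](CN(C)C)[C@H](C(=C)CO[Si](C)(C)C(C)(C)C)CO1 | intermediate (not isolated)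
14 | N-methyl quaternary ammonium iodide of 13 | [I-].O=C1[C@@H](C[N+](C)(C)C)[C@H](C(=C)CO[Si](C)(C)C(C)(C)C)CO1 | intermediate (not isolated)
15 | (S)-4-{3-[(tert-butyldimethylsilyl)oxy]prop-1-en-2-yl}-3-methylidenedihydrofuran-2(3H)-one | O=C1C(=C)[C@H](C(=C)CO[Si](C)(C)C(C)(C)C)CO1 | intermediate
16 | (4S)-4-{3-[(tert-butyldimethylsilyl)oxy]prop-1-en-2-yl}-3-methylidenetetrahydrofuran-2-ol (anomer mixture, C2 undefined) | OC1C(=C)[C@H](C(=C)CO[Si](C)(C)C(C)(C)C)CO1 | intermediate
17 | (R)-2-{3-[(tert-butyldimethylsilyl)oxy]prop-1-en-2-yl}-3-methylidenepent-4-en-1-ol | OC[C@@H](C(=C)CO[Si](C)(C)C(C)(C)C)C(=C)C=C | intermediate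
18 | triethylsilyl ether of 17, (R) | CC[Si](CC)(CC)OC[C@@H](C(=C)CO[Si](C)(C)C(C)(C)C)C(=C)C=C | intermediate
19 | (R,E)-allylboronate, pinB–CH2–CH=C(CH3)–CH(CH2OSiEt3)–C(=CH2)–CH2OTBS (branch trans to CH2B) | CC[Si](CC)(CC)OC[C@@H](C(=C)CO[Si](C)(C)C(C)(C)C)/C(C)=C/CB1OC(C)(C)C(C)(C)O1 | intermediate
20 | (5S)-5-[(1R,2S,3S)-2-ethenyl-1-hydroxy-2-methyl-4-{[(tert-butyldimethylsilyl)oxy]methyl}-3-{[(triethylsilyl)oxy]methyl}pent-4-en-1-yl]dihydrofuran-2(3H)-one | CC[Si](CC)(CC)OC[C@@H](C(=C)CO[Si](C)(C)C(C)(C)C)[C@](C)(C=C)[C@@H](O)[C@H]1OC(=O)CC1 | intermediate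
21 | 2-methylpropanoate (C9 isobutyrate) of 20 | CC[Si](CC)(CC)OC[C@@H](C(=C)CO[Si](C)(C)C(C)(C)C)[C@](C)(C=C)[C@@H](OC(=O)C(C)C)[C@H]1OC(=O)CC1 | intermediate
22 | 21 with phenylselanyl at C11 (lactone C3; epimers, C11 undefined) | CC[Si](CC)(CC)OC[C@@H](C(=C)CO[Si](C)(C)C(C)(C)C)[C@](C)(C=C)[C@@H](OC(=O)C(C)C)[C@H]1OC(=O)C([Se]c2ccccc2)C1 | intermediate (not isolated)
23 | 21 with hydroxymethyl and phenylselanyl at C11 (epimers, C11 undefined) | CC[Si](CC)(CC)OC[C@@H](C(=C)CO[Si](C)(C)C(C)(C)C)[C@](C)(C=C)[C@@H](OC(=O)C(C)C)[C@H]1OC(=O)C(CO)([Se]c2ccccc2)C1 | intermediate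
24 | selenoxide of 23 | CC[Si](CC)(CC)OC[C@@H](C(=C)CO[Si](C)(C)C(C)(C)C)[C@](C)(C=C)[C@@H](OC(=O)C(C)C)[C@H]1OC(=O)C(CO)([Se](=O)c2ccccc2)C1 | intermediate (not isolated)
25 | α-(hydroxymethyl)butenolide (C7=C11, C13–OH; C6–OSiEt3, C15–OTBS, C9 isobutyrate) | CC[Si](CC)(CC)OC[C@@H](C(=C)CO[Si](C)(C)C(C)(C)C)[C@](C)(C=C)[C@@H](OC(=O)C(C)C)[C@H]1OC(=O)C(CO)=C1 | intermediate
26 | α-[(phenylsulfanyl)methyl]butenolide (C6–OSiEt3) | CC[Si](CC)(CC)OC[C@@H](C(=C)CO[Si](C)(C)C(C)(C)C)[C@](C)(C=C)[C@@H](OC(=O)C(C)C)[C@H]1OC(=O)C(CSc2ccccc2)=C1 | intermediate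
27 | C6 primary alcohol of 26 | OC[C@@H](C(=C)CO[Si](C)(C)C(C)(C)C)[C@](C)(C=C)[C@@H](OC(=O)C(C)C)[C@H]1OC(=O)C(CSc2ccccc2)=C1 | intermediate
28 | seco-aldehyde (cyclisation precursor), (5S,10S,9R,8S) | O=C[C@@H](C(=C)CO[Si](C)(C)C(C)(C)C)[C@](C)(C=C)[C@@H](OC(=O)C(C)C)[C@H]1OC(=O)C(CSc2ccccc2)=C1 | intermediate
29 | 15-O-(tert-butyldimethylsilyl) ether of the target | C=C[C@@]1(C)[C@H](C(=C)CO[Si](C)(C)C(C)(C)C)[C@@H](O)[C@@H]2C(=C)C(=O)O[C@@H]2[C@@H]1OC(=O)C(C)C | intermediate
30 | CNP0298885.1: cis-fused α-methylene γ-lactone (C8–O, C7–C11) on the cyclohexane, 6-hydroxy, 9-isobutyrate, 10-methyl-10-vinyl, 5-(3-hydroxyprop-1-en-2-yl) | C=C[C@@]1(C)[C@H](C(=C)CO)[C@@H](O)[C@@H]2C(=C)C(=O)O[C@@H]2[C@@H]1OC(=O)C(C)C | target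

**Step count**

Total: 19 steps. Longest linear sequence: 17 steps (steps 3–19, from 2-bromoprop-2-en-1-ol).

**Steps most likely to fail**

Step 18 (Proposed new method). What may go wrong: reduction of the butenolide or of the product α-methylene lactone in competition with ketyl formation; protonation of the C11 samarium enolate before thiolate is lost; conjugate re-addition of thiolate to the new methylene lactone; acyl transfer of the lactone to the C6 alkoxide. The fallback uses known chemistry, sets out from 21 and returns at 30. Compound 21 is selenenylated as in step 13 to 22, and NaIO4 gives the selenoxide F1, which eliminates to the C11-unsubstituted butenolide F2. PPTS in MeOH gives the primary alcohol F3 and Dess–Martin oxidation the aldehyde F4. The established SmI2/MeOH ketyl–olefin cyclisation onto the unsaturated lactone gives the cis-fused hydroxy lactone F5. TESCl and imidazole give the C6 triethylsilyl ether F6. LiN(SiMe3)2 and Eschenmoser's salt give the Mannich base F7, MeI the ammonium iodide F8 and NaHCO3 the α-methylene lactone F9. HF·pyridine removes both silyl groups to give 30.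

Step 11. What may go wrong: slow addition of the congested pinacol boronate, during which aldehyde 3 epimerises at C8 or oligomerises, and loss of facial selectivity if the mixture has to be heated. The fallback sets out from 19 and returns at 20. n-BuLi at −78 °C converts 19 into the lithium n-butyl boronate complex F10, and trifluoroacetic anhydride opens it to the allyl borinic ester F11. F11 should add to 3 at −78 °C through the same closed chair (borinic-ester allylboration), giving 20 after hydrolysis.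

Step 13. What may go wrong: competing deprotonation of the isobutyrate, or attack of the lactone enolate on the neighbouring ester (acyl transfer), under lithium amide conditions. The fallback sets out from 21 and returns at 23. Soft enolisation with TMSOTf and Et3N gives the silyl ketene acetal F12, and PhSeCl converts it into 22. A second soft enolisation gives the α-seleno silyl ketene acetal F13, and Mukaiyama aldol addition to monomeric formaldehyde with BF3·OEt2 at −78 °C gives 23.

**Further compounds**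

F1 | step 18 | selenoxide of 22 | CC[Si](CC)(CC)OC[C@@H](C(=C)CO[Si](C)(C)C(C)(C)C)[C@](C)(C=C)[C@@H](OC(=O)C(C)C)[C@H]1OC(=O)C([Se](=O)c2ccccc2)C1
F2 | step 18 | C11-unsubstituted butenolide (C6–OSiEt3) | CC[Si](CC)(CC)OC[C@@H](C(=C)CO[Si](C)(C)C(C)(C)C)[C@](C)(C=C)[C@@H](OC(=O)C(C)C)[C@H]1OC(=O)C=C1
F3 | step 18 | C6 primary alcohol of F2 | OC[C@@H](C(=C)CO[Si](C)(C)C(C)(C)C)[C@](C)(C=C)[C@@H](OC(=O)C(C)C)[C@H]1OC(=O)C=C1
F4 | step 18 | C6 aldehyde of F2 | O=C[C@@H](C(=C)CO[Si](C)(C)C(C)(C)C)[C@](C)(C=C)[C@@H](OC(=O)C(C)C)[C@H]1OC(=O)C=C1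
F5 | step 18 | cis-fused hydroxy lactone with C11H2 (15-O-TBS) | C=C[C@@]1(C)[C@H](C(=C)CO[Si](C)(C)C(C)(C)C)[C@@H](O)[C@@H]2CC(=O)O[C@@H]2[C@@H]1OC(=O)C(C)C
F6 | step 18 | C6 triethylsilyl ether of F5 | C=C[C@@]1(C)[C@H](C(=C)CO[Si](C)(C)C(C)(C)C)[C@@H](O[Si](CC)(CC)CC)[C@@H]2CC(=O)O[C@@H]2[C@@H]1OC(=O)C(C)C
F7 | step 18 | C11 (dimethylamino)methyl lactone (Mannich base, C11 undefined) | C=C[C@@]1(C)[C@H](C(=C)CO[Si](C)(C)C(C)(C)C)[C@@H](O[Si](CC)(CC)CC)[C@@H]2C(CN(C)C)C(=O)O[C@@H]2[C@@H]1OC(=O)C(C)C
F8 | step 18 | trimethylammonium iodide of F7 | [I-].C=C[C@@]1(C)[C@H](C(=C)CO[Si](C)(C)C(C)(C)C)[C@@H](O[Si](CC)(CC)CC)[C@@H]2C(C[N+](C)(C)C)C(=O)O[C@@H]2[C@@H]1OC(=O)C(C)C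
F9 | step 18 | 6-O-triethylsilyl 15-O-tert-butyldimethylsilyl ether of the target | C=C[C@@]1(C)[C@H](C(=C)CO[Si](C)(C)C(C)(C)C)[C@@H](O[Si](CC)(CC)CC)[C@@H]2C(=C)C(=O)O[C@@H]2[C@@H]1OC(=O)C(C)C
F10 | step 11 | lithium n-butyl boronate complex of 19 | [Li+].CCCC[B-]1(C/C=C(C)/[C@@H](CO[Si](CC)(CC)CC)C(=C)CO[Si](C)(C)C(C)(C)C)OC(C)(C)C(C)(C)O1
F11 | step 11 | allyl(n-butyl)borinic ester of pinacol mono(trifluoroacetate) | CCCCB(C/C=C(C)/[C@@H](CO[Si](CC)(CC)CC)C(=C)CO[Si](C)(C)C(C)(C)C)OC(C)(C)C(C)(C)OC(=O)C(F)(F)F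
F12 | step 13 | trimethylsilyl ketene acetal of lactone 21 | CC[Si](CC)(CC)OC[C@@H](C(=C)CO[Si](C)(C)C(C)(C)C)[C@](C)(C=C)[C@@H](OC(=O)C(C)C)[C@H]1OC(O[Si](C)(C)C)=CC1
F13 | step 13 | trimethylsilyl ketene acetal of seleno lactone 22 | CC[Si](CC)(CC)OC[C@@H](C(=C)CO[Si](C)(C)C(C)(C)C)[C@](C)(C=C)[C@@H](OC(=O)C(C)C)[C@H]1OC(O[Si](C)(C)C)=C([Se]c2ccccc2)C1
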